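**Assumptions.** Grignard reagents that deliver carbon are numbered as starting materials. The (2R,5R)-amine is assumed to induce the (3R)-cyclobutanone in step 6; if the sense is opposite, its (2S,5S)-antipode is used in the same way.

## Retrosynthetic overview

1. Target ⇐ intramolecular aldol of a keto-aldehyde: the six-membered ring is closed last onto a cyclopentanone, giving the bicyclo[3.2.1]octan-8-one.
2. Cyclopentanone with the allyl-bearing quaternary carbon ⇐ oxocarbenium-triggered semipinacol ring expansion of a 1-(penta-1,4-dien-2-yl)cyclobutanol with the C2 cation from 1,1,2,2-tetramethoxyethane (key step, four → five).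
3. Cyclobutanol ⇐ 2-methoxy-3-aryl-4-methylcyclobutanone + ethynyl and allyl Grignard reagents (addition, then carbomagnesiation).
4. Cyclobutanone ⇐ auxiliary-controlled keteniminium/alkene cyclisation of a methoxyacetamide with (E)-isoelemicin.
5. (E)-Isoelemicin ⇐ p-cresol (dibromination, methoxylation/methylation, benzylic oxidation, EtMgBr/dehydration). Ring order: four → five → six.

## Route

Step 1
Reactants: 1 4-methylphenol
Product: 2 2,6-dibromo-4-methylphenol
Conditions: Br2 (2.05 equiv), AcOH, 15 °C → rt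
Reagents that add atoms: bromine (BrBr)
Why: Electrophilic aromatic bromination; the hydroxyl directs to both ortho positions because para is blocked.

Step 2
Reactants: 2 2,6-dibromo-4-methylphenol
Product: 4 1,2,3-trimethoxy-5-methylbenzene, via sodium 2,6-dimethoxy-4-methylphenolate 3 (not isolated)
Conditions: NaOMe (6 equiv), CuI (10 mol %), DMF–MeOH, 115 °C; then MeI (5 equiv), 40 °C
Reagents that add atoms: sodium methoxide ([Na+].[O-]C); iodomethane (CI)
Why: Ullmann-type copper-catalysed methoxylation of both aryl bromides, then Williamson O-methylation of the phenolate in the same pot.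

Step 3
Reactants: 4 1,2,3-trimethoxy-5-methylbenzene
Product: 5 3,4,5-trimethoxybenzaldehyde
Conditions: IBX (3 equiv), DMSO–fluorobenzene (1:2), 85 °C
Reagents that add atoms: 2-iodoxybenzoic acid, IBX (O=C1OI(=O)(O)c2ccccc12)
Why: IBX benzylic oxidation (single-electron oxidation of the electron-rich arene) stops at the aldehyde.

Step 4
Reactants: 5 3,4,5-trimethoxybenzaldehyde; 6 ethylmagnesium bromide
Product: 8 1,2,3-trimethoxy-5-[(1E)-prop-1-en-1-yl]benzene, via 1-(3,4,5-trimethoxyphenyl)propan-1-ol 7 (not isolated)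
Conditions: EtMgBr (1.2 equiv), THF, 0 °C; aq. NH4Cl; crude alcohol, p-TsOH·H2O (5 mol %), toluene, 80 °C (Dean–Stark)
Reagents that add atoms: none
Why: Grignard addition, then E1 dehydration through the stabilised benzylic cation gives the conjugated alkene with E geometry under thermodynamic control.

Step 5
Reactants: 9 methoxyacetyl chloride; 10 (2R,5R)-2,5-dimethylpyrrolidine
Product: 11 1-[(2R,5R)-2,5-dimethylpyrrolidin-1-yl]-2-methoxyethan-1-one
Conditions: Et3N (1.5 equiv), CH2Cl2, 0 °C → rt
Reagents that add atoms: none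
Why: N-acylation (Schotten–Baumann type) installs the C2-symmetric chiral auxiliary.

Step 6
Reactants: 11 1-[(2R,5R)-2,5-dimethylpyrrolidin-1-yl]-2-methoxyethan-1-one (1.3 equiv); 8 1,2,3-trimethoxy-5-[(1E)-prop-1-en-1-yl]benzene
Product: 14 (2R,3R,4S)-2-methoxy-4-methyl-3-(3,4,5-trimethoxyphenyl)cyclobutan-1-one, via keteniminium triflate 12 (not isolated), via cyclobutaniminium triflate 13 (not isolated)
Conditions: Tf2O (1.4 equiv), 2,4,6-collidine (1.5 equiv), ClCH2CH2Cl, −25 → 40 °C; then H2O/NaHCO3, rt; then Et3N (20 mol %), CH2Cl2, rt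
Reagents that add atoms: water (O)
Why: Ghosez keteniminium–alkene [2+2] cyclisation, a stepwise cationic process in which the CHMe alkene carbon adds to the central keteniminium carbon and the benzylic cation closes on the methoxy-enamine carbon; the C2-symmetric pyrrolidine shields one face so the aryl-bearing C3 is set as R, the E-alkene gives the trans C3/C4 pair, and base equilibration of the two enolisable α-centres leaves the all-trans ketone.

Step 7
Reactants: 14 (2R,3R,4S)-2-methoxy-4-methyl-3-(3,4,5-trimethoxyphenyl)cyclobutan-1-one; 15 ethynylmagnesium bromide; 16 allylmagnesium bromide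
Product: 18 (1R,2R,3R,4S)-2-methoxy-4-methyl-1-(penta-1,4-dien-2-yl)-3-(3,4,5-trimethoxyphenyl)cyclobutan-1-ol, via bromomagnesium 1-ethynylcyclobutanolate 17 (not isolated)
Conditions: HC≡CMgBr (1.3 equiv), THF, −78 → 0 °C; then allylMgBr (4 equiv), CuI (10 mol %), THF–Et2O, 0 °C → rt; aq. NH4Cl
Reagents that add atoms: none
Why: 1,2-Addition of the acetylide anti to the cis-disposed 2-methoxy and 4-methyl groups sets C1 (alkynyl cis to aryl), and copper-catalysed alkoxide-directed allylmagnesiation (carbometalation of a propargylic alkoxide) puts allyl on the proximal alkyne carbon, giving the 1,1-disubstituted alkene after protonolysis.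

Step 8
Reactants: 19 2,2-dimethoxyacetaldehyde (commercial 60 % aqueous solution)
Product: 20 1,1,2,2-tetramethoxyethane
Conditions: HC(OMe)3 (6 equiv), MeOH, p-TsOH·H2O (2 mol %), rt → 50 °C; NaOMe quench, distil
Reagents that add atoms: trimethyl orthoformate (COC(OC)OC)
Why: Acid-catalysed acetalisation, with the orthoformate also scavenging water.

Step 9
Reactants: 18 (1R,2R,3R,4S)-2-methoxy-4-methyl-1-(penta-1,4-dien-2-yl)-3-(3,4,5-trimethoxyphenyl)cyclobutan-1-ol; 20 1,1,2,2-tetramethoxyethane (2 equiv)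
Product: 22 (2S,3S,4R,5R)-5-methoxy-3-methyl-2-(prop-2-en-1-yl)-2-(2,3,3-trimethoxypropyl)-4-(3,4,5-trimethoxyphenyl)cyclopentan-1-one, via trimethylsilyl ether 21 (not isolated)
Conditions: TMSOTf (1.3 equiv), 2,6-lutidine (1.1 equiv), CH2Cl2, −78 °C, 15 min; then 20, −78 → −30 °C; aq. NaHCO3
Reagents that add atoms: none
Why: Proposed new method: an intermolecular oxocarbenium (Prins-type) semipinacol ring expansion in which TMSOTf ionises 20 to MeO+=CH–CH(OMe)2, the 1,1-disubstituted alkene of silyl ether 21 attacks through its CH2 terminus, and the incipient tertiary cation is quenched by anti-periplanar 1,2-shift of the electron-richer CH(CH3) ring carbon (not the inductively deactivated CH(OMe) carbon) with retention, driven by cyclobutane strain release and C=O formation; in the reactive conformer the C1–O bond eclipses C=CH2 (least A1,3 strain), so the allyl arm lies over C2 on the aryl face and the new quaternary centre forms with allyl cis to aryl and the C2 chain cis to methyl (side-chain methoxy carbon as an epimer mixture, corrected in step 10); the closest known chemistry is Overman's intramolecular Prins–pinacol ring-enlarging annulation and halonium- or proton-triggered semipinacol expansions of 1-vinylcyclobutanols.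

Step 10
Reactants: 22 (2S,3S,4R,5R)-5-methoxy-3-methyl-2-(prop-2-en-1-yl)-2-(2,3,3-trimethoxypropyl)-4-(3,4,5-trimethoxyphenyl)cyclopentan-1-one
Product: 24 (1R,2R,3R,5S,6S,7R)-2-hydroxy-1,3-dimethoxy-6-methyl-5-(prop-2-en-1-yl)-7-(3,4,5-trimethoxyphenyl)bicyclo[3.2.1]octan-8-one, via keto aldehyde 23 (not isolated)
Conditions: TFA–H2O (9:1), CH2Cl2, 0 °C → rt; evaporate; then MgBr2·OEt2 (1.5 equiv), Et3N (3 equiv), CH2Cl2, 0 °C → rt
Reagents that add atoms: water (O)
Why: Acetal hydrolysis, then a magnesium-templated intramolecular aldol from the only enolisable ketone α-carbon (the CH(OMe) carbon, whose configuration is reset through the enol) closes the six-membered ring on the face that carries the tether; the chelated Zimmerman–Traxler-type transition state places the new hydroxyl syn to the bridging carbonyl, while the epimerisable α-methoxy aldehyde carbon funnels to the equatorial (exo) methoxy isomer, setting C1, C2 and C3.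

## Compound list

1 | 4-methylphenol (p-cresol) | Cc1ccc(O)cc1 | starting material
2 | 2,6-dibromo-4-methylphenol | Cc1cc(Br)c(O)c(Br)c1 | intermediate
3 | sodium 2,6-dimethoxy-4-methylphenolate | Cc1cc(OC)c([O-])c(OC)c1.[Na+] | intermediate
4 | 1,2,3-trimethoxy-5-methylbenzene | Cc1cc(OC)c(OC)c(OC)c1 | intermediate
5 | 3,4,5-trimethoxybenzaldehyde | O=Cc1cc(OC)c(OC)c(OC)c1 | intermediate
6 | ethylmagnesium bromide | CC[Mg]Br | starting material
7 | 1-(3,4,5-trimethoxyphenyl)propan-1-ol (racemic) | CCC(O)c1cc(OC)c(OC)c(OC)c1 | intermediate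
8 | 1,2,3-trimethoxy-5-[(1E)-prop-1-en-1-yl]benzene ((E)-isoelemicin) | C/C=C/c1cc(OC)c(OC)c(OC)c1 | intermediate
9 | methoxyacetyl chloride | COCC(=O)Cl | starting material
10 | (2R,5R)-2,5-dimethylpyrrolidine (chiral auxiliary) | C[C@@H]1CC[C@@H](C)N1 | starting material
11 | 1-[(2R,5R)-2,5-dimethylpyrrolidin-1-yl]-2-methoxyethan-1-one | C[C@@H]1CC[C@@H](C)N1C(=O)COC | intermediate
12 | (2R,5R)-1-(2-methoxyethenylidene)-2,5-dimethylpyrrolidin-1-ium triflate (keteniminium triflate) | C[C@@H]1CC[C@@H](C)[N+]1=C=COC.[O-]S(=O)(=O)C(F)(F)F | intermediate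
13 | (2R,5R)-1-[(3R,4S)-2-methoxy-4-methyl-3-(3,4,5-trimethoxyphenyl)cyclobutylidene]-2,5-dimethylpyrrolidin-1-ium triflate (cyclobutaniminium triflate, C2 epimers) | C[C@@H]1CC[C@@H](C)[N+]1=C2C(OC)[C@@H](c3cc(OC)c(OC)c(OC)c3)[C@@H]2C.[O-]S(=O)(=O)C(F)(F)F | intermediate
14 | (2R,3R,4S)-2-methoxy-4-methyl-3-(3,4,5-trimethoxyphenyl)cyclobutan-1-one (aryl trans to both neighbours) | O=C1[C@H](OC)[C@@H](c2cc(OC)c(OC)c(OC)c2)[C@@H]1C | intermediate
15 | ethynylmagnesium bromide | C#C[Mg]Br | starting material
16 | allylmagnesium bromide | C=CC[Mg]Br | starting material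
17 | bromomagnesium (1R,2R,3R,4S)-1-ethynyl-2-methoxy-4-methyl-3-(3,4,5-trimethoxyphenyl)cyclobutan-1-olate | C#C[C@@]1(O[Mg]Br)[C@H](OC)[C@@H](c2cc(OC)c(OC)c(OC)c2)[C@@H]1C | intermediate
18 | (1R,2R,3R,4S)-2-methoxy-4-methyl-1-(penta-1,4-dien-2-yl)-3-(3,4,5-trimethoxyphenyl)cyclobutan-1-ol | C=CCC(=C)[C@@]1(O)[C@H](OC)[C@@H](c2cc(OC)c(OC)c(OC)c2)[C@@H]1C | intermediate
19 | 2,2-dimethoxyacetaldehyde | COC(OC)C=O | starting material
20 | 1,1,2,2-tetramethoxyethane | COC(OC)C(OC)OC | intermediate
21 | trimethylsilyl ether of 18 | C=CCC(=C)[C@@]1(O[Si](C)(C)C)[C@H](OC)[C@@H](c2cc(OC)c(OC)c(OC)c2)[C@@H]1C | intermediate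
22 | (2S,3S,4R,5R)-5-methoxy-3-methyl-2-(prop-2-en-1-yl)-2-(2,3,3-trimethoxypropyl)-4-(3,4,5-trimethoxyphenyl)cyclopentan-1-one (epimers at the side-chain CH(OMe)) | C=CC[C@@]1(CC(OC)C(OC)OC)C(=O)[C@H](OC)[C@@H](c2cc(OC)c(OC)c(OC)c2)[C@@H]1C | intermediate
23 | (2S,3S,4R,5R)-5-methoxy-2-(2-methoxy-3-oxopropyl)-3-methyl-2-(prop-2-en-1-yl)-4-(3,4,5-trimethoxyphenyl)cyclopentan-1-one (keto aldehyde, side-chain epimers) | C=CC[C@@]1(CC(OC)C=O)C(=O)[C@H](OC)[C@@H](c2cc(OC)c(OC)c(OC)c2)[C@@H]1C | intermediate
24 | (1R,2R,3R,5S,6S,7R)-2-hydroxy-1,3-dimethoxy-6-methyl-5-(prop-2-en-1-yl)-7-(3,4,5-trimethoxyphenyl)bicyclo[3.2.1]octan-8-one | C=CC[C@@]12C[C@@H](OC)[C@@H](O)[C@@](OC)(C1=O)[C@@H](c1cc(OC)c(OC)c(OC)c1)[C@@H]2C | target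

## Step count and risks

Total steps: 10 (steps 5 and 8 are side-branch preparations). Longest linear sequence: 8 (steps 1, 2, 3, 4, 6, 7, 9, 10).

**Step 6 (auxiliary-controlled keteniminium cyclisation).** An α-methoxy keteniminium has precedent only by analogy with α-amino cases, so both yield and facial control are uncertain. The fallback sets out from 8 (with 9) and returns at 14. Methoxyketene F1 is generated from 9 with Et3N in the presence of 8 and undergoes a thermal ketene–alkene cycloaddition to the racemic all-trans cyclobutanone after Et3N equilibration. The racemate is resolved by preparative chiral SFC; the unwanted (2S,3S,4R)-enantiomer F2 is discarded and 14 is carried on.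

**Step 9 (the proposed new ring expansion).** It may suffer from Friedel–Crafts attack of the cation on the trimethoxyarene, from competing migration of the CH(OMe) carbon, or from modest facial control at the quaternary centre. The fallback uses only known reactions, sets out from 14 (with 19 and 15) and returns at 22. Addition of 15 to 19 gives 1,1-dimethoxybut-3-yn-2-ol F3, and NaH/MeI gives 3,4,4-trimethoxybut-1-yne F4. Its lithium acetylide (n-BuLi, THF, −78 °C) adds to 14 to give the alkynylcyclobutanol F5. Cationic gold(I) ((p-CF3C6H4)3PAuCl/AgSbF6, CH2Cl2; the known ring expansion of 1-alkynylcyclobutanols) gives the (E)-alkylidenecyclopentanone F6. L-Selectride 1,4-reduction then generates the regiodefined enolate, which allyl bromide alkylates anti to the neighbouring methyl group to give 22.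

**Step 10 (aldol diastereoselectivity at the carbinol carbon).** If the cyclisation gives mainly the equatorial alcohol, the fallback sets out from 23 and returns at 24. The C2-epimeric aldol F7 is oxidised with Dess–Martin periodinane to the 2,8-dione F8. L-Selectride (THF, −78 °C) then attacks the less hindered C2 ketone from the equatorial direction to give the axial alcohol 24; the bridging C8 ketone, flanked by two quaternary carbons, is left untouched.

Further compounds
F1 | step 6 | methoxyketene | COC=C=O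
F2 | step 6 | (2S,3S,4R)-2-methoxy-4-methyl-3-(3,4,5-trimethoxyphenyl)cyclobutan-1-one | O=C1[C@@H](OC)[C@H](c2cc(OC)c(OC)c(OC)c2)[C@H]1C
F3 | step 9 | 1,1-dimethoxybut-3-yn-2-ol | COC(OC)C(O)C#C
F4 | step 9 | 3,4,4-trimethoxybut-1-yne | COC(OC)C(OC)C#C
F5 | step 9 | (1R,2R,3R,4S)-2-methoxy-4-methyl-1-(3,4,4-trimethoxybut-1-yn-1-yl)-3-(3,4,5-trimethoxyphenyl)cyclobutan-1-ol | COC(OC)C(OC)C#C[C@@]1(O)[C@H](OC)[C@@H](c2cc(OC)c(OC)c(OC)c2)[C@@H]1C
F6 | step 9 | (2E,3S,4R,5R)-5-methoxy-3-methyl-2-(2,3,3-trimethoxypropylidene)-4-(3,4,5-trimethoxyphenyl)cyclopentan-1-one | COC(OC)C(OC)/C=C1/C(=O)[C@H](OC)[C@@H](c2cc(OC)c(OC)c(OC)c2)[C@@H]1C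
F7 | step 10 | (1R,2S,3R,5S,6S,7R)-2-hydroxy-1,3-dimethoxy-6-methyl-5-(prop-2-en-1-yl)-7-(3,4,5-trimethoxyphenyl)bicyclo[3.2.1]octan-8-one | C=CC[C@@]12C[C@@H](OC)[C@H](O)[C@@](OC)(C1=O)[C@@H](c1cc(OC)c(OC)c(OC)c1)[C@@H]2C
F8 | step 10 | (1S,3R,5S,6S,7R)-1,3-dimethoxy-6-methyl-5-(prop-2-en-1-yl)-7-(3,4,5-trimethoxyphenyl)bicyclo[3.2.1]octane-2,8-dione | C=CC[C@@]12C[C@@H](OC)C(=O)[C@@](OC)(C1=O)[C@@H](c1cc(OC)c(OC)c(OC)c1)[C@@H]2C
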